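**Retrosynthetic overview**

1. Numbering: cycloheptane C1 (quaternary carbinol)–C5 (acyloxy)–C6 (lactone O)–C7–C8–C9 (carbinol)–C10 (methyl C14); side chain C2(=O)–C3–C4(OH)–C15 on C1; lactone C6–O–C12(=O)–C11(=C13)–C7.
2. Enabling feature: O–C9–C10–C1–C2=O is a γ-hydroxy ketone straddling the cycloheptane, and its α-carbon C1 carries the tertiary hydroxyl; the ring bond C9–C10 is therefore the retron of a reductive aldehyde–enone coupling whose enolate is oxygenated at C1.
3. Key disconnection (cycloheptane, formed second): SmI2-induced 7-endo closure C9–C10 of the C9 aldehyde onto the (Z)-enone C10=C1–C2=O of monocyclic lactone 20, with hydroxylation of the enolate in the same flask, setting C9, C10 and C1.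
4. Enone: hydroxyl-directed trans-hydrostannation of the C1≡C10 propargylic alcohol and Pd/Cu acylation with an (R)-3-silyloxybutanoyl thioester (C2–C4, C15). Endgame: C9 silylation, C5 desilylation and acylation, desilylation, release of C11=C13 from its Me2NH adduct.
5. Lactone (formed first): chelation-controlled indium Barbier allylation/lactonisation of (R)-2-hydroxypent-3-ynal (C5 from asymmetric transfer hydrogenation) with a (Z)-2-(bromomethyl)enoate carrying C8–C9 as an acetal, setting C6 and C7.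

Key step: step 13

Remark: centres that are formed as mixtures and erased later are drawn arbitrarily or left undefined (C11 of the amine adducts, drawn 11R; the carbinol of 7; C9 of 19; the enolate geometry of 21; C1 of F1; C2 of F6).

**Route**

Step 1
Reactants: 1 methyl (R)-3-hydroxybutanoate
Product: 2 methyl (R)-3-(tert-butyldimethylsilyloxy)butanoate
Conditions: TBSCl, imidazole, DMF, 0 °C to rt
Reagents that add atoms: tert-butyldimethylsilyl chloride, CC(C)(C)[Si](C)(C)Cl
Why: Imidazole-assisted O-silylation should protect the C4 hydroxyl without touching the stereocentre.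

Step 2
Reactants: 2 methyl (R)-3-(tert-butyldimethylsilyloxy)butanoate
Product: 3 S-ethyl (R)-3-(tert-butyldimethylsilyloxy)butanethioate
Conditions: Me3Al, EtSH, CH2Cl2, 0 °C to rt
Reagents that add atoms: ethanethiol, CCS
Why: Ester-to-thioester exchange by the aluminium thiolate formed in the flask should give the acyl donor for step 11 without affecting the silyl ether or the β-stereocentre.

Step 3
Reactants: 4 methyl 3,3-dimethoxypropanoate
Product: 5 3,3-dimethoxypropanal
Conditions: i-Bu2AlH (1.05 equiv), CH2Cl2, −78 °C; aq. potassium sodium tartrate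
Reagents that add atoms: none
Why: Partial hydride reduction of the ester should stop at the aldehyde because the tetrahedral aluminate survives at −78 °C; the acetal is inert.

Step 4
Reactants: 5 3,3-dimethoxypropanal; 6 methyl acrylate
Product: 7 methyl 3-hydroxy-5,5-dimethoxy-2-methylidenepentanoate (racemic)
Conditions: DABCO (0.3 equiv), MeOH, rt
Reagents that add atoms: none
Why: The Morita–Baylis–Hillman reaction should join the acrylate α-carbon to the aldehyde; the racemic carbinol centre is erased in step 5.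

Step 5
Reactants: 7 methyl 3-hydroxy-5,5-dimethoxy-2-methylidenepentanoate
Product: 8 methyl (2Z)-2-(bromomethyl)-5,5-dimethoxypent-2-enoate
Conditions: NBS, Me2S, CH2Cl2, −20 °C to rt
Reagents that add atoms: N-bromosuccinimide, O=C1CCC(=O)N1Br
Why: Activation of the allylic alcohol by the bromosulfonium salt and SN2′ delivery of bromide should give the thermodynamically preferred (Z)-allyl bromide under neutral conditions that spare the acetal.

Step 6
Reactants: 9 ethyl 2,2-diethoxyacetate; 10 prop-1-ynylmagnesium bromide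
Product: 11 1,1-diethoxypent-3-yn-2-one
Conditions: THF, −78 °C; aq. NH4Cl at −78 °C
Reagents that add atoms: none
Why: Acyl substitution by the alkynyl Grignard reagent should stop at the ketone because the chelated tetrahedral magnesium alkoxide of the α,α-dialkoxy ester persists until the cold quench.

Step 7
Reactants: 11 1,1-diethoxypent-3-yn-2-one
Product: 12 (2R)-1,1-diethoxypent-3-yn-2-ol
Conditions: RuCl[(S,S)-TsDPEN](p-cymene) (1 mol %), i-PrOH, rt
Reagents that add atoms: none
Why: Noyori asymmetric transfer hydrogenation of the ynone, with the alkynyl group in the aryl-like position of the six-membered hydride-transfer transition state, should set C5 with the (S,S)-ligand (descriptor R because the acetal carbon outranks the alkyne).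

Step 8
Reactants: 12 (2R)-1,1-diethoxypent-3-yn-2-ol; 8 methyl (2Z)-2-(bromomethyl)-5,5-dimethoxypent-2-enoate
Product: 15 (4S,5R)-4-(2,2-dimethoxyethyl)-5-[(1R)-1-hydroxybut-2-yn-1-yl]-3-methylideneoxolan-2-one, via hydroxy ynal 13 (not isolated), via hydroxy ester 14 (not isolated)
Conditions: 1 M aq. HCl, THF, 40 °C; then K2HPO4 to pH 7, 8, In powder, THF/H2O, rt; then toluene, 80 °C
Reagents that add atoms: water, O
Why: Indium-mediated Barbier allylation in water then lactonisation, in which the hydroxy ynal set free from the acetal is attacked within a Cram chelate (indium bridging the aldehyde oxygen and the free C5 hydroxyl) to give the syn C5/C6 relationship, the (Z)-allyl bromide reacts at its γ-carbon through a chair transition state to give the syn C6/C7 adduct, and heating closes the cis-4,5-disubstituted α-methylene lactone (first ring).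

Step 9
Reactants: 15 (4S,5R)-4-(2,2-dimethoxyethyl)-5-[(1R)-1-hydroxybut-2-yn-1-yl]-3-methylideneoxolan-2-one
Product: 16 (4S,5R)-4-(2,2-dimethoxyethyl)-5-[(1S,2Z)-1-hydroxy-2-(tributylstannyl)but-2-en-1-yl]-3-methylideneoxolan-2-one
Conditions: [Cp*RuCl]4 (2.5 mol %), Bu3SnH, CH2Cl2, rt
Reagents that add atoms: tributyltin hydride, CCCC[SnH](CCCC)CCCC
Why: Hydroxyl-directed ruthenium-catalysed trans-hydrostannation (hydrogen bond from the propargylic OH to the Ru–Cl unit) should place tin on C1 next to the carbinol and hydrogen trans to it on C10, fixing C14 trans to C5, while alkenes are not touched.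

Step 10
Reactants: 16 (4S,5R)-4-(2,2-dimethoxyethyl)-5-[(1S,2Z)-1-hydroxy-2-(tributylstannyl)but-2-en-1-yl]-3-methylideneoxolan-2-one
Product: 17 (3R,4S,5R)-3-[(dimethylamino)methyl]-4-(2,2-dimethoxyethyl)-5-[(1S,2Z)-1-hydroxy-2-(tributylstannyl)but-2-en-1-yl]oxolan-2-one
Conditions: Me2NH (2 M in THF), THF, 0 °C to rt
Reagents that add atoms: dimethylamine, CNC
Why: Aza-Michael addition should mask the α-methylene lactone against SmI2 before a second Michael acceptor is present; the alkenylstannane does not react.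

Step 11
Reactants: 17 (3R,4S,5R)-3-[(dimethylamino)methyl]-4-(2,2-dimethoxyethyl)-5-[(1S,2Z)-1-hydroxy-2-(tributylstannyl)but-2-en-1-yl]oxolan-2-one; 3 S-ethyl (R)-3-(tert-butyldimethylsilyloxy)butanethioate
Product: 18 (3R,4S,5R)-5-[(1R,2Z,5R)-5-(tert-butyldimethylsilyloxy)-2-ethylidene-1-hydroxy-3-oxohexyl]-3-[(dimethylamino)methyl]-4-(2,2-dimethoxyethyl)oxolan-2-one
Conditions: Pd2(dba)3 (5 mol %), P(2-furyl)3, Cu(O2PPh2) (1.5 equiv), THF, 45 °C
Reagents that add atoms: none
Why: Liebeskind–Srogl thioester–stannane coupling (zerovalent palladium inserts into the C–S bond, the monovalent copper phosphinate takes up thiolate and tin, the neighbouring hydroxyl assists the tin transfer) should form C1–C2 with retention of geometry, giving the (Z)-enone with C14 cis to the acyl group.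

Step 12
Reactants: 18 (3R,4S,5R)-5-[(1R,2Z,5R)-5-(tert-butyldimethylsilyloxy)-2-ethylidene-1-hydroxy-3-oxohexyl]-3-[(dimethylamino)methyl]-4-(2,2-dimethoxyethyl)oxolan-2-one
Product: 20 (3R,4S,5R)-5-[(1R,2Z,5R)-5-(tert-butyldimethylsilyloxy)-2-ethylidene-3-oxo-1-(triethylsilyloxy)hexyl]-3-[(dimethylamino)methyl]-4-(2-oxoethyl)oxolan-2-one, via pyridinium acetal 19 (not isolated)
Conditions: Et3SiOTf, 2,4,6-collidine, CH2Cl2, 0 °C; then H2O, rt
Reagents that add atoms: triethylsilyl triflate, CC[Si](CC)(CC)OS(=O)(=O)C(F)(F)F; water, O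
Why: The silyl triflate/collidine pair should silylate the C5 hydroxyl and convert the dimethyl acetal into a pyridinium O,N-acetal that water hydrolyses to the C9 aldehyde under non-acidic conditions, so the TBS ether and the (Z)-enone survive and no lactol can form.

Step 13
Reactants: 20 (3R,4S,5R)-5-[(1R,2Z,5R)-5-(tert-butyldimethylsilyloxy)-2-ethylidene-3-oxo-1-(triethylsilyloxy)hexyl]-3-[(dimethylamino)methyl]-4-(2-oxoethyl)oxolan-2-one
Product: 22 (3R,3aS,5R,6S,7S,8S,8aR)-7-[(3R)-3-(tert-butyldimethylsilyloxy)butanoyl]-3-[(dimethylamino)methyl]-5,7-dihydroxy-6-methyl-8-(triethylsilyloxy)octahydro-2H-cyclohepta[b]furan-2-one, via samarium enolate 21 (not isolated)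
Conditions: SmI2 (2.5 equiv), HMPA, THF, −78 °C, slow addition of 20; then 2-(phenylsulfonyl)-3-phenyloxaziridine, −78 to −40 °C; aq. NH4Cl
Reagents that add atoms: 2-(phenylsulfonyl)-3-phenyloxaziridine, O=S(=O)(c1ccccc1)N1OC1c1ccccc1
Why: Proposed new method: SmI2/HMPA reduces the C9 aldehyde to a ketyl that adds to C10, the β-carbon of the tethered (Z)-enone, a second SmI2 reduces the α-keto radical to the regiodefined trivalent samarium enolate 21, and this tetrasubstituted enolate is hydroxylated at C1 by the N-sulfonyloxaziridine before any proton source is admitted; the closest known chemistry is the SmI2 ketyl–olefin cyclisation onto α,β-unsaturated carbonyl compounds (endo closures to seven- and eight-membered rings included) with sequenced trapping of the samarium enolate by carbon electrophiles, and the oxaziridine hydroxylation of alkali-metal enolates. The cycloheptane is closed in the 7-endo-trig mode, preferred to 6-exo attack at C1 because C10 is the polarity-matched β-position and C1 is fully substituted. C10 is controlled by the (Z)-geometry of the enone (C14 cis to the acyl group, C10–H towards C5) together with the tether, which can reach only the alkene face on the side of C6, so that C14 ends trans to the C5 oxygen. C9 is controlled by the ketyl oxygen and its bulky Sm(HMPA)n shell lying antiperiplanar to the C10=C1 bond in the transition state, which puts the C9 oxygen trans to C14. C1 is controlled by O-transfer to the enolate face opposite to the C5 silyl ether and the C9 samarium alkoxide, that is syn to the small C14 methyl group. The step needs chemoselectivity for the aldehyde–enone pair, secured by masking the α-methylene lactone as its Me2NH adduct, and an enolate without a β-leaving group or internal proton source, secured by the C5 triethylsilyl ether.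

Step 14
Reactants: 22 (3R,3aS,5R,6S,7S,8S,8aR)-7-[(3R)-3-(tert-butyldimethylsilyloxy)butanoyl]-3-[(dimethylamino)methyl]-5,7-dihydroxy-6-methyl-8-(triethylsilyloxy)octahydro-2H-cyclohepta[b]furan-2-one
Product: 23 (3R,3aS,5R,6S,7S,8S,8aR)-5-(tert-butyldimethylsilyloxy)-7-[(3R)-3-(tert-butyldimethylsilyloxy)butanoyl]-3-[(dimethylamino)methyl]-7-hydroxy-6-methyl-8-(triethylsilyloxy)octahydro-2H-cyclohepta[b]furan-2-one
Conditions: TBSCl, imidazole, DMF, rt
Reagents that add atoms: tert-butyldimethylsilyl chloride, CC(C)(C)[Si](C)(C)Cl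
Why: O-Silylation should take place only at the secondary C9 hydroxyl, since the tertiary C1 hydroxyl does not react with the silyl chloride.

Step 15
Reactants: 23 (3R,3aS,5R,6S,7S,8S,8aR)-5-(tert-butyldimethylsilyloxy)-7-[(3R)-3-(tert-butyldimethylsilyloxy)butanoyl]-3-[(dimethylamino)methyl]-7-hydroxy-6-methyl-8-(triethylsilyloxy)octahydro-2H-cyclohepta[b]furan-2-one
Product: 24 (3R,3aS,5R,6S,7S,8S,8aR)-5-(tert-butyldimethylsilyloxy)-7-[(3R)-3-(tert-butyldimethylsilyloxy)butanoyl]-3-[(dimethylamino)methyl]-7,8-dihydroxy-6-methyloctahydro-2H-cyclohepta[b]furan-2-one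
Conditions: PPTS (2 equiv), MeOH/CH2Cl2, 0 °C to rt
Reagents that add atoms: none
Why: Acid-catalysed methanolysis should cleave the triethylsilyl ether at C5 much faster than the two TBS ethers, exposing only the hydroxyl that is to be acylated.

Step 16
Reactants: 24 (3R,3aS,5R,6S,7S,8S,8aR)-5-(tert-butyldimethylsilyloxy)-7-[(3R)-3-(tert-butyldimethylsilyloxy)butanoyl]-3-[(dimethylamino)methyl]-7,8-dihydroxy-6-methyloctahydro-2H-cyclohepta[b]furan-2-one; 25 (2S)-2-methylbutanoic anhydride
Product: 26 (3R,3aS,5R,6S,7S,8S,8aR)-5-(tert-butyldimethylsilyloxy)-7-[(3R)-3-(tert-butyldimethylsilyloxy)butanoyl]-3-[(dimethylamino)methyl]-7-hydroxy-6-methyl-2-oxooctahydro-2H-cyclohepta[b]furan-8-yl (2S)-2-methylbutanoate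
Conditions: DMAP, Et3N, CH2Cl2, rt to 35 °C
Reagents that add atoms: none
Why: DMAP-catalysed acyl transfer should esterify the only secondary hydroxyl (C5), the tertiary C1 hydroxyl being unreactive, and the anhydride avoids ketene-type epimerisation of the (S)-acyl unit.

Step 17
Reactants: 26 (3R,3aS,5R,6S,7S,8S,8aR)-5-(tert-butyldimethylsilyloxy)-7-[(3R)-3-(tert-butyldimethylsilyloxy)butanoyl]-3-[(dimethylamino)methyl]-7-hydroxy-6-methyl-2-oxooctahydro-2H-cyclohepta[b]furan-8-yl (2S)-2-methylbutanoate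
Product: 27 (3R,3aS,5R,6S,7S,8S,8aR)-3-[(dimethylamino)methyl]-5,7-dihydroxy-7-[(3R)-3-hydroxybutanoyl]-6-methyl-2-oxooctahydro-2H-cyclohepta[b]furan-8-yl (2S)-2-methylbutanoate
Conditions: HF·pyridine, pyridine, THF, 0 °C to rt
Reagents that add atoms: none
Why: Buffered fluoride desilylation should free the C9 and C4 hydroxyls without touching the lactone, the ester or the tertiary α-ketol.

Step 18
Reactants: 27 (3R,3aS,5R,6S,7S,8S,8aR)-3-[(dimethylamino)methyl]-5,7-dihydroxy-7-[(3R)-3-hydroxybutanoyl]-6-methyl-2-oxooctahydro-2H-cyclohepta[b]furan-8-yl (2S)-2-methylbutanoate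
Product: 29 (3aS,5R,6S,7S,8S,8aR)-5,7-dihydroxy-7-[(3R)-3-hydroxybutanoyl]-6-methyl-3-methylidene-2-oxooctahydro-2H-cyclohepta[b]furan-8-yl (2S)-2-methylbutanoate, via ammonium iodide 28 (not isolated)
Conditions: MeI, MeCN, rt; then aq. NaHCO3, CH2Cl2, rt
Reagents that add atoms: none
Why: N-Methylation and mild base-induced E1cB (Hofmann-type) loss of trimethylamine should regenerate the α-methylene lactone, erasing C11, without affecting the hydroxyls, the ketone or the ester.

**Compound list**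

1 | methyl (R)-3-hydroxybutanoate | COC(=O)C[C@@H](C)O | starting material
2 | methyl (R)-3-(tert-butyldimethylsilyloxy)butanoate | COC(=O)C[C@@H](C)O[Si](C)(C)C(C)(C)C | intermediate
3 | S-ethyl (R)-3-(tert-butyldimethylsilyloxy)butanethioate | CCSC(=O)C[C@@H](C)O[Si](C)(C)C(C)(C)C | intermediate
4 | methyl 3,3-dimethoxypropanoate | COC(=O)CC(OC)OC | starting material
5 | 3,3-dimethoxypropanal | O=CCC(OC)OC | intermediate
6 | methyl acrylate | C=CC(=O)OC | starting material
7 | methyl 3-hydroxy-5,5-dimethoxy-2-methylidenepentanoate (racemic) | COC(=O)C(=C)C(O)CC(OC)OC | intermediate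
8 | methyl (2Z)-2-(bromomethyl)-5,5-dimethoxypent-2-enoate | COC(=O)/C(CBr)=C/CC(OC)OC | intermediate
9 | ethyl 2,2-diethoxyacetate | CCOC(=O)C(OCC)OCC | starting material
10 | prop-1-ynylmagnesium bromide | CC#C[Mg]Br | starting material
11 | 1,1-diethoxypent-3-yn-2-one | CC#CC(=O)C(OCC)OCC | intermediate
12 | (2R)-1,1-diethoxypent-3-yn-2-ol | CC#C[C@H](C(OCC)OCC)O | intermediate
13 | (2R)-2-hydroxypent-3-ynal | CC#C[C@H](C=O)O | intermediate (not isolated)
14 | methyl (3S,4R,5R)-3-(2,2-dimethoxyethyl)-4,5-dihydroxy-2-methylideneoct-6-ynoate | COC(=O)C(=C)[C@H](CC(OC)OC)[C@@H](O)[C@H](O)C#CC | intermediate (not isolated)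
15 | (4S,5R)-4-(2,2-dimethoxyethyl)-5-[(1R)-1-hydroxybut-2-yn-1-yl]-3-methylideneoxolan-2-one | C=C1C(=O)O[C@@H]([C@H](O)C#CC)[C@H]1CC(OC)OC | intermediate
16 | (4S,5R)-4-(2,2-dimethoxyethyl)-5-[(1S,2Z)-1-hydroxy-2-(tributylstannyl)but-2-en-1-yl]-3-methylideneoxolan-2-one | C=C1C(=O)O[C@@H]([C@H](O)/C(=C/C)[Sn](CCCC)(CCCC)CCCC)[C@H]1CC(OC)OC | intermediate
17 | (3R,4S,5R)-3-[(dimethylamino)methyl]-4-(2,2-dimethoxyethyl)-5-[(1S,2Z)-1-hydroxy-2-(tributylstannyl)but-2-en-1-yl]oxolan-2-one | CN(C)C[C@@H]1C(=O)O[C@@H]([C@H](O)/C(=C/C)[Sn](CCCC)(CCCC)CCCC)[C@H]1CC(OC)OC | intermediate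
18 | (3R,4S,5R)-5-[(1R,2Z,5R)-5-(tert-butyldimethylsilyloxy)-2-ethylidene-1-hydroxy-3-oxohexyl]-3-[(dimethylamino)methyl]-4-(2,2-dimethoxyethyl)oxolan-2-one | CN(C)C[C@@H]1C(=O)O[C@@H]([C@H](O)/C(=C/C)C(=O)C[C@@H](C)O[Si](C)(C)C(C)(C)C)[C@H]1CC(OC)OC | intermediate
19 | C9 2,4,6-trimethylpyridinium O,N-acetal triflate of the C5-O-triethylsilyl ether of 18 | CN(C)C[C@@H]1C(=O)O[C@@H]([C@H](O[Si](CC)(CC)CC)/C(=C/C)C(=O)C[C@@H](C)O[Si](C)(C)C(C)(C)C)[C@H]1CC(OC)[n+]1c(C)cc(C)cc1C.[O-]S(=O)(=O)C(F)(F)F | intermediate (not isolated)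
20 | (3R,4S,5R)-5-[(1R,2Z,5R)-5-(tert-butyldimethylsilyloxy)-2-ethylidene-3-oxo-1-(triethylsilyloxy)hexyl]-3-[(dimethylamino)methyl]-4-(2-oxoethyl)oxolan-2-one | CN(C)C[C@@H]1C(=O)O[C@@H]([C@H](O[Si](CC)(CC)CC)/C(=C/C)C(=O)C[C@@H](C)O[Si](C)(C)C(C)(C)C)[C@H]1CC=O | intermediate
21 | cyclised bis(diiodosamarium) C9 alkoxide / C1=C2 enolate from 20 | CN(C)C[C@@H]1C(=O)O[C@@H]2[C@H]1C[C@@H](O[Sm](I)I)[C@H](C)C(=C(O[Sm](I)I)C[C@@H](C)O[Si](C)(C)C(C)(C)C)[C@H]2O[Si](CC)(CC)CC | intermediate (not isolated)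
22 | (3R,3aS,5R,6S,7S,8S,8aR)-7-[(3R)-3-(tert-butyldimethylsilyloxy)butanoyl]-3-[(dimethylamino)methyl]-5,7-dihydroxy-6-methyl-8-(triethylsilyloxy)octahydro-2H-cyclohepta[b]furan-2-one | CN(C)C[C@@H]1C(=O)O[C@@H]2[C@H]1C[C@@H](O)[C@H](C)[C@@](O)(C(=O)C[C@@H](C)O[Si](C)(C)C(C)(C)C)[C@H]2O[Si](CC)(CC)CC | intermediate
23 | (3R,3aS,5R,6S,7S,8S,8aR)-5-(tert-butyldimethylsilyloxy)-7-[(3R)-3-(tert-butyldimethylsilyloxy)butanoyl]-3-[(dimethylamino)methyl]-7-hydroxy-6-methyl-8-(triethylsilyloxy)octahydro-2H-cyclohepta[b]furan-2-one | CN(C)C[C@@H]1C(=O)O[C@@H]2[C@H]1C[C@@H](O[Si](C)(C)C(C)(C)C)[C@H](C)[C@@](O)(C(=O)C[C@@H](C)O[Si](C)(C)C(C)(C)C)[C@H]2O[Si](CC)(CC)CC | intermediate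
24 | (3R,3aS,5R,6S,7S,8S,8aR)-5-(tert-butyldimethylsilyloxy)-7-[(3R)-3-(tert-butyldimethylsilyloxy)butanoyl]-3-[(dimethylamino)methyl]-7,8-dihydroxy-6-methyloctahydro-2H-cyclohepta[b]furan-2-one | CN(C)C[C@@H]1C(=O)O[C@@H]2[C@H]1C[C@@H](O[Si](C)(C)C(C)(C)C)[C@H](C)[C@@](O)(C(=O)C[C@@H](C)O[Si](C)(C)C(C)(C)C)[C@H]2O | intermediate
25 | (2S)-2-methylbutanoic anhydride | CC[C@H](C)C(=O)OC(=O)[C@@H](C)CC | starting material
26 | (3R,3aS,5R,6S,7S,8S,8aR)-5-(tert-butyldimethylsilyloxy)-7-[(3R)-3-(tert-butyldimethylsilyloxy)butanoyl]-3-[(dimethylamino)methyl]-7-hydroxy-6-methyl-2-oxooctahydro-2H-cyclohepta[b]furan-8-yl (2S)-2-methylbutanoate | CN(C)C[C@@H]1C(=O)O[C@@H]2[C@H]1C[C@@H](O[Si](C)(C)C(C)(C)C)[C@H](C)[C@@](O)(C(=O)C[C@@H](C)O[Si](C)(C)C(C)(C)C)[C@H]2OC(=O)[C@@H](C)CC | intermediate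
27 | (3R,3aS,5R,6S,7S,8S,8aR)-3-[(dimethylamino)methyl]-5,7-dihydroxy-7-[(3R)-3-hydroxybutanoyl]-6-methyl-2-oxooctahydro-2H-cyclohepta[b]furan-8-yl (2S)-2-methylbutanoate | CN(C)C[C@@H]1C(=O)O[C@@H]2[C@H]1C[C@@H](O)[C@H](C)[C@@](O)(C(=O)C[C@@H](C)O)[C@H]2OC(=O)[C@@H](C)CC | intermediate
28 | trimethylammonium iodide from N-methylation of 27 | C[N+](C)(C)C[C@@H]1C(=O)O[C@@H]2[C@H]1C[C@@H](O)[C@H](C)[C@@](O)(C(=O)C[C@@H](C)O)[C@H]2OC(=O)[C@@H](C)CC.[I-] | intermediate (not isolated)
29 | (3aS,5R,6S,7S,8S,8aR)-5,7-dihydroxy-7-[(3R)-3-hydroxybutanoyl]-6-methyl-3-methylidene-2-oxooctahydro-2H-cyclohepta[b]furan-8-yl (2S)-2-methylbutanoate | C=C1C(=O)O[C@@H]2[C@H]1C[C@@H](O)[C@H](C)[C@@](O)(C(=O)C[C@@H](C)O)[C@H]2OC(=O)[C@@H](C)CC | target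

**Step count and risks**

Total step count: 18. Longest linear sequence: 14 steps (4 to 29 through steps 3–5 and 8–18).

Steps most likely to fail:

Step 13 (Proposed new method). The 7-endo closure may be outrun by 1,4-reduction of the enone, by pinacol-type dimerisation or by aldol-type closure at C1; the samarium enolate may be protonated before O-transfer, or the oxygenation may show poor facial selectivity. The fallback separates ring closure from hydroxylation and uses only known reaction types. It sets out from 20: SmI2/HMPA cyclisation in the presence of t-BuOH should give the C1-protonated ketone, 22 without its C1 hydroxyl F1. Thermodynamic enol silylation (Me3SiOTf, Et3N, CH2Cl2) should give the tetrasubstituted C1=C2 trimethylsilyl enol ether carrying a C9 trimethylsilyl ether F2. OsO4 (cat.)/NMO oxidation of the silyl enol ether, anti to the allylic C5 oxygen, followed by citric acid in MeOH, should return the route at 22.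

Step 11. Tin transfer at the fully substituted C1 may be slow, so that protodestannylation or loss of the (Z)-geometry competes with acylation. The fallback sets out from 17 and changes the C1–C2 bond formation to an aldehyde addition. Et3SiCl/imidazole should give the C5-O-triethylsilyl ether of 17 F3. I2 in CH2Cl2 at 0 °C should give the (Z)-alkenyl iodide with iodine in place of tin F4. CrCl2/NiCl2-mediated Nozaki–Hiyama–Kishi addition to (R)-3-(tert-butyldimethylsilyloxy)butanal F5 (from 2 with i-Bu2AlH at −78 °C) should give the C2 allylic alcohol F6. Dess–Martin oxidation should give the C5-O-triethylsilyl ether of 18 F7, and the conditions of step 12 should convert F7 into 20, where the route is rejoined.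

Step 8. The free hydroxy ynal may oligomerise when it is liberated, the facial selectivity of the chelated addition may erode, or the acetal of 8 may hydrolyse early.

**Further compounds**

F1 | step 13 | 22 without the C1 hydroxyl (C1–H, epimer mixture) | CN(C)C[C@@H]1C(=O)O[C@@H]2[C@H]1C[C@@H](O)[C@H](C)C(C(=O)C[C@@H](C)O[Si](C)(C)C(C)(C)C)[C@H]2O[Si](CC)(CC)CC
F2 | step 13 | C1=C2 trimethylsilyl enol ether of F1 with C9 trimethylsilyl ether | CN(C)C[C@@H]1C(=O)O[C@@H]2[C@H]1C[C@@H](O[Si](C)(C)C)[C@H](C)C(=C(O[Si](C)(C)C)C[C@@H](C)O[Si](C)(C)C(C)(C)C)[C@H]2O[Si](CC)(CC)CC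
F3 | step 11 | C5-O-triethylsilyl ether of 17 | CN(C)C[C@@H]1C(=O)O[C@@H]([C@H](O[Si](CC)(CC)CC)/C(=C/C)[Sn](CCCC)(CCCC)CCCC)[C@H]1CC(OC)OC
F4 | step 11 | (Z)-alkenyl iodide from F3 (iodine on C1) | CN(C)C[C@@H]1C(=O)O[C@@H]([C@H](O[Si](CC)(CC)CC)/C(I)=C/C)[C@H]1CC(OC)OC
F5 | step 11 | (R)-3-(tert-butyldimethylsilyloxy)butanal | O=CC[C@@H](C)O[Si](C)(C)C(C)(C)C
F6 | step 11 | C2 allylic alcohol from F4 and F5 (C2 epimer mixture) | CN(C)C[C@@H]1C(=O)O[C@@H]([C@H](O[Si](CC)(CC)CC)/C(=C/C)C(O)C[C@@H](C)O[Si](C)(C)C(C)(C)C)[C@H]1CC(OC)OC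
F7 | step 11 | C5-O-triethylsilyl ether of 18 | CN(C)C[C@@H]1C(=O)O[C@@H]([C@H](O[Si](CC)(CC)CC)/C(=C/C)C(=O)C[C@@H](C)O[Si](C)(C)C(C)(C)C)[C@H]1CC(OC)OC
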